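(All runs come from a simulation with made-up constants, noise included.)

We will stop this flask early, and the reckoning below says how early. It is the delta flask itself, followed so far.

| flask | substrate | partner | free catalyst | second catalyst | remark | time |
|---|---|---|---|---|---|---|
| delta | 1 M | 1.1 equiv | 0.1 mol% | 15 mol% | the very flask that is asked about, followed so far |  |
| alpha | 1 M | 1.7 equiv | 0.1 mol% | 15 mol% | run made earlier |  |
| flask | 1.0 M | 1.10 equiv | 0.1 mol% | 15 mol% |  | 20 min |

| run | time / min | open intermediate / % | product / % |
|---|---|---|---|
| delta | 0.167 | 8.8 | 0.5 |
| delta | 0.417 | 9.7 | 2.4 |
| delta | 1.50 | 10.1 | 7.8 |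
| delta | 6.00 | 7.8 | 28.7 |
| alpha | 0.200 | 10.4 | 2.1 |
| alpha | 1.00 | 9.3 | 8.0 |
| alpha | 4.00 | 7.5 | 28.8 |
| alpha | 20.0 | 2.3 | 74.9 |

(scatter of a reading: 0.5 percentage points)

- the best time, 20 min at the latest, for open intermediate
- the amount of open intermediate, in percent of the substrate charged, at that time

- the numbers in the tables scatter with a standard deviation of 0.5 percentage points
- a reading or a percentage of product counts all its forms, free or not

After a fast burst, open intermediate tracks the material not yet product. Over four readings past the burst, two in delta and two in alpha up to 6.00 min, the ratio reads 10.6 %. We call this the open share, the pre-equilibrium fraction: open intermediate divided by all material not yet product, every form of product counted. Near the peak, product is then the small correction.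

Take the settings in turn. By hand, more partner should speed product and pull open intermediate down sooner, with the open share unmoved. The runs show this. Product reads 28.7 % in delta at 6.00 min and 28.8 % in alpha at 4.00 min, a time ratio of 1.50 against a partner ratio of 1.55. Open intermediate at those points reads 7.8 % and 7.5 %.

By hand, free catalyst should change how fast the burst comes. Second catalyst should change how fast product forms. Both runs carry the same loadings, so the readings cannot test either.

Our reckoning puts the peak where the burst ends, near 0.417 min:

peak = open share × (1 − product) = 10.6 % × (1 − 2.4 %) = 10.4 %

The forecast gives 10.2 % at 0.5 min, a lower amount and a later time than ours: “The peak therefore comes right after the burst”.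

The flask gives 10.1 % at 0.378 min. The forecast's amount stands within the margin, and its time is 1.32 times the flask's.

    substrate + free catalyst ⇌ free catalyst + open intermediate (K = 0.120, k = 25.0 M⁻¹ s⁻¹)
    partner + catalyst intermediate → second catalyst + product (k = 5.40 M⁻¹ s⁻¹)
    second catalyst + open intermediate ⇌ catalyst intermediate (K = 0.0130 M⁻¹, k = 0.700 M⁻¹ s⁻¹)
    crystals ⇌ product, rate k4*(cs4 - [product]) while solid is left; crystals form when [product] > cs4 (solubility = 0.0510 M, k = 4.60 s⁻¹)

At 20.0 min this flask holds 58.9 % product, crystals included. The open share then gives 4.36 % open intermediate, and the flask holds 4.32 %. The neighbour charged with 0.40 M of substrate keeps the equivalents and loadings and runs for the same time. It reaches 18.4 % product at 20.0 min, so the same line gives 8.65 %. That neighbour holds 8.62 % open intermediate at 20.0 min.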